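(The constants used here belong to no real substance; the flask was simulated.)

Two stirred tanks and a closed flask receive the same D, and each is asked how much of what became J or L is still J.

| flask | D | remark | time |
|---|---|---|---|
| green | 10 mM | one stirred flow tank at steady state, fed with the mixture as stated, mean residence time 6.00 s |  |
| ochre | 10 mM | a closed flask charged with all of it at once and left for 2.0 s | 2.0 s |
| teal | 10 mM | one stirred flow tank at steady state, fed with the mixture as stated, mean residence time 2.0 s |  |

    D + J → 2 J (k1 = 159 /M/s)
    D → J (k2 = 0.0303 /s)
    D ⇌ X (K3 = 0.636, k3 = 0.182 /s)
    J ⇌ L (K4 = 0.904, k4 = 0.0711 /s)

- the stated concentrations are those of everything mixed, before any reaction; amounts are the same in each set-up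
- run time (ochre): 2.0 s

1. the set-up with the highest share of J in all that became J or L, at the outlet or at the end ("none" if the first two lie within 2 percentage points) (green / ochre / teal / none)
2. share of J in all that became J or L, at the outlet or at the end, green
3. share of J in all that became J or L, at the outlet or at the end, ochre
4. share of J in all that became J or L, at the outlet or at the end, teal

Step 4 turns J into L at 0.0711 /s, so J of age 2.0 s has had 0.142 turnovers: the turnover count, forward constant times mean age of J. For a small count n, [L]/[J] is about n, and the share of J is 1/(1+n). A tank's L balance gives exactly [L]/[J] = n/(1+n/K4), with the mean residence time as age. By my reckoning, teal therefore gives 89.1 % and green 77.5 %.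

The ochre flask needs a bracket: its J is younger than the run. No J is charged: step 2 seeds it, and step 1, pseudo-first-order in J while [D] stays near its charge, multiplies it at 1.59 /s, so the growth exponent over the run is 3.18. J present from the start would keep 86.8 %, a loose lower bound. Since making speeds up, even making tightens this: mean age 1.00 s, share 93.4 %. Steady exponential growth gives the upper bound: mean age 0.542 s, share 96.3 %, and falling [D] slows the growth and so ages J. My bracket stands above teal, so I choose ochre.

The forecast gives green 77.5 % and teal 89.1 %, puts ochre at 95.3 % because “little time has passed for J to convert to L”, and picks ochre; its ochre value lies inside the bracket.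

The simulation gives green 77.5 %, teal 89.1 % and ochre 95.3 %, so ochre is best.

Ochre's reading means 0.0493 turnovers, a fraction 0.347 of the 0.142 on offer, so mean age is about a third of the run. The neighbouring ochre flask, read at 8.0 s with amounts held, offers 0.569 turnovers; J made evenly over that time gives 77.9 %. Its share of J reads 76.8 %, less than teal's 89.1 %, with D down to 2.51 % of the charge.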